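## Analysis of the target

The target (25) is a flavone: benzene ring A is fused to 4-pyranone ring C, and ring B is bonded to C2. Ring A is hexasubstituted, with the free hydroxyl at C5, methoxy groups at C6, C7 and C8, and the fusion atoms C4a and C8a, so it carries five oxygens and no hydrogen. Ring C bears a methoxy group at C3. Ring B is 1,2,4,5-tetrasubstituted, with a methoxy group at C2' and a catechol at C4'/C5'. There is no stereocentre, so the problem is regiochemical: eight oxygen substituents must be placed, three of them (O5, O4', O5') as free hydroxyls and five as methyl ethers. The catechol and the pentaoxygenated ring A are easily oxidised towards quinones, the polyether ring A is sensitive to strong acids, and the C2–C3 double bond and the C4 carbonyl accept nucleophiles and hydride. A classical route through an aryl ketone would need acylation of a pentaoxygenated benzene at its last free carbon under acidic conditions. The strategy rests on C4: it is a single carbonyl carbon between C4a of ring A and the C3–C2 unit, so it can enter as carbon monoxide between an aryl iodide at C4a (whose ortho phenol becomes O1) and a terminal arylalkyne that supplies C3, C2 and ring B.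

## Retrosynthetic reasoning

**25 from 24.** The three O–benzyl bonds at O5, O4' and O5' are cut last. Every oxygen that ends as a hydroxyl is carried as a benzyl ether and every oxygen that ends as a methoxy group is carried as a methyl ether from the start. The hydroxyl/methoxy pattern is thus written into the building blocks, and a single hydrogenolysis reveals it without touching a methyl ether.

**24 from 23.** The O–CH3 bond at O3 is cut. In 23 the 3-hydroxyl is the only free hydroxyl, so the methylation needs no selectivity.

**23 from 21 (through epoxide 22).** The C3–O bond is cut. A flavone made from a terminal alkyne has hydrogen at C3, so this oxygen is added afterwards by epoxidation of the C2–C3 double bond and acid opening of 22. This order keeps the alkyne partner simple. It requires O5 to be masked, because a free phenol on the pentaoxygenated ring would not survive the oxidant; this is a further reason for the benzyl ether at O5.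

**21 from 10, 17 and 18 (through 19 and 20).** Three bonds are cut: C4a–C4, C4–C3 and O1–C2. C4 becomes carbon monoxide 18, ring A becomes iodophenol 10, and C3, C2 and ring B become alkyne 17. The cut is made here because every other way of joining ring A to C4 needs an aryl ketone of ring A, that is, an acylation of an acid-sensitive polyether. In 10 the iodine marks the one carbon of ring A without oxygen, so the position of the carbonyl is not in question. The two partners are of similar size and the step is convergent. In the forward direction, CO must insert before the alkyne couples, and the phenol must close the six-membered ring through ynone 19 and its amine adduct 20, not the five-membered one.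

**10 from 9.** The C–I bond is cut. Phenol 9 has one ring hydrogen, ortho to the free hydroxyl, so electrophilic iodination can go to one place only.

**9 from 6, 6 from 5, 5 from 2, 2 from 1.** Both flanking C–O bonds are traced back to C–Br bonds of the symmetric dibromide 2, which comes from 1 by twofold bromination. The two bromines are converted one at a time (2 to 5, benzylation to 6, then 6 to 9). The two oxygens are therefore different from the moment they are made. Hydroxylating both bromines of 2 at once would save a step, but it would leave two equivalent phenols to be told apart by a statistical monobenzylation.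

**17 from 16, 16 from 14, 14 from 13, 13 from 11.** The alkyne is cut to aldehyde 16 (one-carbon homologation). The formyl group of 16 is cut from arene 14, where the position para to one benzyloxy group and ortho to the methoxy group is the most nucleophilic. The methyl ether of 14 is cut to phenol 13, whose C–O bond comes from the formyl group of commercial aldehyde 11 by oxidative aryl migration through formate 12. The catechol therefore arrives already benzylated.

## Alternatives that were turned down

**Alternative 1:** Threefold methoxylation of a brominated quercetin ether.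
- Disconnection: the three C–OMe bonds at C6, C8 and C2'.
- Forward key step: quercetin A3 would be ketalised at the catechol, methylated at O3 and O7, and brominated three times to the 6,8,2'-tribromide A2. NaOMe with CuBr in DMF/MeOH would then replace all three bromines to give A1, and acid would remove the ketal.
- In its favour: A3 is cheap and already holds the whole skeleton including the C3 oxygen. The sequence is about half as long as the chosen one and needs neither CO nor a dioxirane. On step economy it is clearly stronger.
- Against it: the third bromine must enter ring B, which is deactivated by its bond to the electron-poor C2. It must go ortho to that bond, in competition with the less hindered position next to O4', and only after ring A is saturated. The HBr set free endangers the ketal. The substitution must then succeed at three different sites, one next to the C5 phenoxide and one hindered at C2'. Reductive loss of bromine can compete at each site, and methoxide can also attack C2 of the pyranone. Any shortfall gives mixtures of nearly identical flavones.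
- Comparison: the chosen route is longer, but each oxygen sits where the starting materials put it, and no methoxy group is made by substitution on the finished flavone.

**Alternative 2:** Biomimetic folding of a methoxylated polyketo ester.
- Disconnection: C4a–C8a of ring A and O1–C2 of ring C, back to the open-chain tetraketo ester A5.
- Forward key step: Mg(OMe)2 would make the single methylene carbon (C4a) attack the ester carbon (C8a). After aromatisation the new phenol would condense with the aryl ketone to give the 5,7-dihydroxyflavone A4. Selective methylation at O7 and debenzylation would follow.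
- In its favour: two rings form in one operation, no halogen or transition metal is needed, and in principle every oxygen is fixed by the chain. In bonds formed per step it is stronger than the chosen key step.
- Against it: A5 has three enolisable methoxy-bearing methine carbons besides the methylene, so the methylene is not the only nucleophile. Aldol closures from the methine carbons and O-cyclisations to pyranones compete with the intended Claisen closure. Assembling A5 by repeated Claisen condensations of methoxyacetyl units is long and passes through unstable intermediates. A4 also carries one hydroxyl too many.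
- Comparison: the chosen route starts from arenes that already have the oxygen pattern, and leaves only one bond-forming event uncertain.

**Alternative 3:** Ketyl pinacol closure of the C3–C4 bond.
- Disconnection: C3–C4, back to dialdehyde A7.
- Forward key step: SmI2 would reduce the aromatic aldehyde (C4) to a ketyl that adds to the tethered aliphatic aldehyde (C3), giving the 2,3-trans-3,4-cis flavan-3,4-diol A6. Oxidation of both alcohols (the resulting 3,4-dione is the keto form of the flavonol), methylation and debenzylation would follow.
- In its favour: the C3 oxygen is in place when ring C forms, so no late hydroxylation is needed. Divalent samarium is mild towards benzyl and methyl ethers, and chelation should give the cis-diol. On the C3 oxygen it is stronger than the chosen route.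
- Against it: three stereocentres are made only to be erased. A7 needs a salicylaldehyde of ring A, which means the same pentaoxygenated arene as here plus a formyl group. A7 also contains an α-aryl-α-aryloxy aldehyde that enolises and eliminates aryloxide readily. SmI2 itself cleaves carbon–oxygen bonds α to a carbonyl group, which threatens the tether directly. After the key step four operations remain, against three here.
- Comparison: the chosen route makes C4 directly at the ketone oxidation level from CO and has no stereochemistry to control or discard.

Key step: step 10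

Remark: the target has no stereocentre. The only chiral compound on the route is epoxide 22, formed as a racemate, necessarily cis-fused and not isolated. Enaminone 20 is drawn as its E isomer, although either geometry can close.

## Route

Step 1
Reactants: 1 1,2,3-trimethoxybenzene
Product: 2 1,5-dibromo-2,3,4-trimethoxybenzene
Conditions: NBS (2.2 equiv), MeCN, rt → 50 °C
Reagents that add atoms: N-bromosuccinimide, O=C1CCC(=O)N1Br
Why: Twofold electrophilic aromatic bromination. C4 and C6 are each para to one outer methoxy group and ortho to the other, whereas C5 is para only to the central methoxy group, which is twisted out of conjugation, so the 4,6-dibromide should form.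

Step 2
Reactants: 2 1,5-dibromo-2,3,4-trimethoxybenzene
Product: 5 5-bromo-2,3,4-trimethoxyphenol, via aryllithium 3 (not isolated), via lithium aryltrimethoxyborate 4 (not isolated)
Conditions: n-BuLi (1.0 equiv), THF, −78 °C; B(OMe)3, −78 °C → rt; AcOH, 30 % H2O2, 0 °C → rt
Reagents that add atoms: hydrogen peroxide, OO (the phenol oxygen); n-butyllithium, [Li]CCCC, and trimethyl borate, COB(OC)OC, leave atoms only in intermediates 3 and 4
Why: Bromine–lithium exchange with one equivalent of n-BuLi should stop after one bromine, since a second exchange would have to build a dianion, and the low temperature keeps 3 from deprotonating unreacted 2. Borylation and oxidative aryl shift from boron to oxygen (ipso-hydroxylation of an arylboron compound) give the phenol.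

Step 3
Reactants: 5 5-bromo-2,3,4-trimethoxyphenol
Product: 6 1-(benzyloxy)-5-bromo-2,3,4-trimethoxybenzene
Conditions: BnBr, K2CO3, DMF, rt
Reagents that add atoms: benzyl bromide, BrCc1ccccc1
Why: Williamson ether synthesis on the only phenol; this fixes which of the two former bromine positions becomes O5 of the flavone.

Step 4
Reactants: 6 1-(benzyloxy)-5-bromo-2,3,4-trimethoxybenzene
Product: 9 5-(benzyloxy)-2,3,4-trimethoxyphenol, via aryllithium 7 (not isolated), via lithium aryltrimethoxyborate 8 (not isolated)
Conditions: n-BuLi (1.05 equiv), THF, −78 °C; B(OMe)3, −78 °C → rt; AcOH, 30 % H2O2, 0 °C → rt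
Reagents that add atoms: hydrogen peroxide, OO (the phenol oxygen); n-butyllithium, [Li]CCCC, and trimethyl borate, COB(OC)OC, leave atoms only in intermediates 7 and 8
Why: The same bromine–lithium exchange, borylation and oxidation sequence as in step 2. At −78 °C the exchange is much faster than attack of n-BuLi on the benzylic C–H of the ether.

Step 5
Reactants: 9 5-(benzyloxy)-2,3,4-trimethoxyphenol
Product: 10 3-(benzyloxy)-2-iodo-4,5,6-trimethoxyphenol
Conditions: NIS (1.05 equiv), MeCN, 0 °C, dark
Reagents that add atoms: N-iodosuccinimide, O=C1CCC(=O)N1I
Why: Electrophilic aromatic iodination of a phenol. The ring has a single C–H, ortho to the free hydroxyl and to the benzyloxy group, so only one iodide can form.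

Step 6
Reactants: 11 3,4-bis(benzyloxy)benzaldehyde
Product: 13 3,4-bis(benzyloxy)phenol, via aryl formate 12 (not isolated)
Conditions: mCPBA, CH2Cl2, rt; aq NaHCO3 wash; K2CO3 (cat.), MeOH, rt
Reagents that add atoms: 3-chloroperbenzoic acid, O=C(OO)c1cccc(Cl)c1
Why: Baeyer–Villiger oxidation of an electron-rich benzaldehyde (Dakin-type): the alkoxy-substituted aryl group migrates in preference to hydrogen. The formate is then cleaved by methanolysis.

Step 7
Reactants: 13 3,4-bis(benzyloxy)phenol
Product: 14 1,2-bis(benzyloxy)-4-methoxybenzene
Conditions: MeI, K2CO3, acetone, reflux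
Reagents that add atoms: iodomethane, CI
Why: Williamson methylation of the only phenol; this oxygen becomes the 2'-methoxy group.

Step 8
Reactants: 14 1,2-bis(benzyloxy)-4-methoxybenzene
Product: 16 4,5-bis(benzyloxy)-2-methoxybenzaldehyde, via aryl iminium chloride 15 (not isolated)
Conditions: POCl3, DMF, 0 → 70 °C; aq NaOAc, rt
Reagents that add atoms: N,N-dimethylformamide, CN(C)C=O (the formyl carbon); water, O (the aldehyde oxygen on hydrolysis); phosphoryl chloride, O=P(Cl)(Cl)Cl, gives only the chloride of intermediate 15
Why: Vilsmeier–Haack formylation of a trialkoxybenzene. The chloroiminium ion attacks the carbon para to one benzyloxy group and ortho to the methoxy group; the other free positions are activated by one ortho oxygen only or are flanked on both sides.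

Step 9
Reactants: 16 4,5-bis(benzyloxy)-2-methoxybenzaldehyde
Product: 17 1,2-bis(benzyloxy)-4-ethynyl-5-methoxybenzene
Conditions: dimethyl (1-diazo-2-oxopropyl)phosphonate, K2CO3, MeOH/THF, rt
Reagents that add atoms: dimethyl (1-diazo-2-oxopropyl)phosphonate, COP(=O)(OC)C(=[N+]=[N-])C(C)=O
Why: Seyferth–Gilbert homologation with the Ohira–Bestmann reagent. Methanolysis of the acetyl group frees the diazomethylphosphonate anion, which adds to the aldehyde and eliminates phosphate; loss of N2 and a 1,2-hydrogen shift give the terminal alkyne. The mild base leaves the ethers untouched.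

Step 10
Reactants: 10 3-(benzyloxy)-2-iodo-4,5,6-trimethoxyphenol; 17 1,2-bis(benzyloxy)-4-ethynyl-5-methoxybenzene; 18 carbon monoxide
Product: 21 5,4',5'-tribenzyloxy-6,7,8,2'-tetramethoxyflavone, via 2-hydroxyaryl ynone 19 (not isolated), via enaminone 20 (not isolated)
Conditions: PdCl2(PPh3)2 (5 mol %), CO (1 atm), Et2NH, 60 °C
Reagents that add atoms: carbon monoxide, [C-]#[O+] (reactant 18, becomes C4 and its oxygen); diethylamine, CCNCC (held only in intermediate 20)
Why: The divalent palladium precatalyst is reduced in the amine to zerovalent palladium, which inserts into the C–I bond of 10; CO then inserts to give an aroyl palladium species, and the alkyne 17, deprotonated by diethylamine, is transferred to palladium and reductively eliminated to give ynone 19 (bonds C4a–C4 and C4–C3). Diethylamine adds to the β-carbon of 19 to give enaminone 20, and the ortho phenol displaces the amine at C2 by addition–elimination (bond O1–C2). The closest known reaction type is the carbonylative Sonogashira coupling of 2-iodophenols with terminal arylalkynes with cyclisation to flavones in the same flask. Ring C closes in the 6-endo mode: 6-endo-dig counted on the triple bond of 19, 6-endo-trig addition–elimination at the stage of 20. No stereocentre is formed. The step needs carbonylation to precede alkynylation; the electron-rich aryl–palladium bond flanked by two oxygens should take up CO readily, and leaving out copper slows direct alkyne transfer. It also needs six-membered to beat five-membered closure, which the amine adduct secures because C2 is its only electrophilic carbon. Only one phenol is free and the iodine sits on the only oxygen-free carbon of ring A, so one flavone alone can result.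

Step 11
Reactants: 21 5,4',5'-tribenzyloxy-6,7,8,2'-tetramethoxyflavone
Product: 23 5,4',5'-tribenzyloxy-3-hydroxy-6,7,8,2'-tetramethoxyflavone, via racemic 2,3-epoxide 22 (not isolated)
Conditions: DMDO (acetone solution, excess in portions), CH2Cl2, 0 °C → rt; evaporate; TsOH·H2O (cat.), CH2Cl2, rt
Reagents that add atoms: dimethyldioxirane, CC1(C)OO1
Why: Epoxidation of the C2–C3 double bond of a flavone by a dioxirane, a known reaction type, gives the racemic cis-fused epoxide 22. Acid opens it at C2 (cation stabilised by O1 and ring B), and loss of the C3 proton gives the 3-hydroxyflavone, so both stereocentres of 22 disappear again.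

Step 12
Reactants: 23 5,4',5'-tribenzyloxy-3-hydroxy-6,7,8,2'-tetramethoxyflavone
Product: 24 5,4',5'-tribenzyloxy-3,6,7,8,2'-pentamethoxyflavone
Conditions: MeI, K2CO3, DMF, rt
Reagents that add atoms: iodomethane, CI
Why: Williamson methylation of the only free hydroxyl; the enolic 3-hydroxyl next to the carbonyl is acidic enough for K2CO3.

Step 13
Reactants: 24 5,4',5'-tribenzyloxy-3,6,7,8,2'-pentamethoxyflavone
Product: 25 5,4',5'-trihydroxy-3,6,7,8,2'-pentamethoxyflavone
Conditions: H2 (1 atm), Pd/C (10 wt %), EtOAc/MeOH, rt; work-up under argon
Reagents that add atoms: none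
Why: Hydrogenolysis of three benzyl aryl ethers over Pd/C. Methyl ethers are inert, and the tetrasubstituted C2–C3 double bond of a 3-methoxyflavone is not readily hydrogenated at atmospheric pressure.

## Compound list

1 | 1,2,3-trimethoxybenzene | COc1cccc(OC)c1OC | starting material
2 | 1,5-dibromo-2,3,4-trimethoxybenzene | COc1c(Br)cc(Br)c(OC)c1OC | intermediate
3 | (5-bromo-2,3,4-trimethoxyphenyl)lithium (not isolated) | [Li]c1cc(Br)c(OC)c(OC)c1OC | intermediate
4 | lithium (5-bromo-2,3,4-trimethoxyphenyl)trimethoxyborate (not isolated) | [Li+].CO[B-](OC)(OC)c1cc(Br)c(OC)c(OC)c1OC | intermediate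
5 | 5-bromo-2,3,4-trimethoxyphenol | COc1c(O)cc(Br)c(OC)c1OC | intermediate
6 | 1-(benzyloxy)-5-bromo-2,3,4-trimethoxybenzene | COc1c(OCc2ccccc2)cc(Br)c(OC)c1OC | intermediate
7 | [5-(benzyloxy)-2,3,4-trimethoxyphenyl]lithium (not isolated) | [Li]c1cc(OCc2ccccc2)c(OC)c(OC)c1OC | intermediate
8 | lithium [5-(benzyloxy)-2,3,4-trimethoxyphenyl]trimethoxyborate (not isolated) | [Li+].CO[B-](OC)(OC)c1cc(OCc2ccccc2)c(OC)c(OC)c1OC | intermediate
9 | 5-(benzyloxy)-2,3,4-trimethoxyphenol | COc1c(O)cc(OCc2ccccc2)c(OC)c1OC | intermediate
10 | 3-(benzyloxy)-2-iodo-4,5,6-trimethoxyphenol | COc1c(O)c(I)c(OCc2ccccc2)c(OC)c1OC | intermediate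
11 | 3,4-bis(benzyloxy)benzaldehyde | O=Cc1ccc(OCc2ccccc2)c(OCc2ccccc2)c1 | starting material
12 | 3,4-bis(benzyloxy)phenyl formate (not isolated) | O=COc1ccc(OCc2ccccc2)c(OCc2ccccc2)c1 | intermediate
13 | 3,4-bis(benzyloxy)phenol | Oc1ccc(OCc2ccccc2)c(OCc2ccccc2)c1 | intermediate
14 | 1,2-bis(benzyloxy)-4-methoxybenzene | COc1ccc(OCc2ccccc2)c(OCc2ccccc2)c1 | intermediate
15 | N-{[4,5-bis(benzyloxy)-2-methoxyphenyl]methylidene}-N-methylmethanaminium chloride (not isolated) | C[N+](C)=Cc1cc(OCc2ccccc2)c(OCc2ccccc2)cc1OC.[Cl-] | intermediate
16 | 4,5-bis(benzyloxy)-2-methoxybenzaldehyde | COc1cc(OCc2ccccc2)c(OCc2ccccc2)cc1C=O | intermediate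
17 | 1,2-bis(benzyloxy)-4-ethynyl-5-methoxybenzene | C#Cc1cc(OCc2ccccc2)c(OCc2ccccc2)cc1OC | intermediate
18 | carbon monoxide | [C-]#[O+] | starting material
19 | 1-[6-(benzyloxy)-2-hydroxy-3,4,5-trimethoxyphenyl]-3-[4,5-bis(benzyloxy)-2-methoxyphenyl]prop-2-yn-1-one (not isolated) | COc1cc(OCc2ccccc2)c(OCc2ccccc2)cc1C#CC(=O)c1c(O)c(OC)c(OC)c(OC)c1OCc1ccccc1 | intermediate
20 | (E)-1-[6-(benzyloxy)-2-hydroxy-3,4,5-trimethoxyphenyl]-3-[4,5-bis(benzyloxy)-2-methoxyphenyl]-3-(diethylamino)prop-2-en-1-one (not isolated) | CCN(CC)/C(=C/C(=O)c1c(O)c(OC)c(OC)c(OC)c1OCc1ccccc1)c1cc(OCc2ccccc2)c(OCc2ccccc2)cc1OC | intermediate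
21 | 5,4',5'-tribenzyloxy-6,7,8,2'-tetramethoxyflavone | COc1cc(OCc2ccccc2)c(OCc2ccccc2)cc1-c1cc(=O)c2c(OCc3ccccc3)c(OC)c(OC)c(OC)c2o1 | intermediate
22 | 5,4',5'-tribenzyloxy-2,3-epoxy-6,7,8,2'-tetramethoxyflavanone (racemate, one enantiomer drawn, epoxide cis-fused to ring C; not isolated) | COc1cc(OCc2ccccc2)c(OCc2ccccc2)cc1[C@]12O[C@H]1C(=O)c1c(OCc3ccccc3)c(OC)c(OC)c(OC)c1O2 | intermediate
23 | 5,4',5'-tribenzyloxy-3-hydroxy-6,7,8,2'-tetramethoxyflavone | COc1cc(OCc2ccccc2)c(OCc2ccccc2)cc1-c1oc2c(OC)c(OC)c(OC)c(OCc3ccccc3)c2c(=O)c1O | intermediate
24 | 5,4',5'-tribenzyloxy-3,6,7,8,2'-pentamethoxyflavone | COc1cc(OCc2ccccc2)c(OCc2ccccc2)cc1-c1oc2c(OC)c(OC)c(OC)c(OCc3ccccc3)c2c(=O)c1OC | intermediate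
25 | 5,4',5'-trihydroxy-3,6,7,8,2'-pentamethoxyflavone | COc1cc(O)c(O)cc1-c1oc2c(OC)c(OC)c(OC)c(O)c2c(=O)c1OC | target

## Step count and least certain steps

Total: 13 steps. Longest linear sequence: 9 steps (steps 1–5 and 10–13, from 1). The ring B branch (steps 6–9, from 11) joins at step 10.

**Step 10 (key step).** The most likely failure is loss of the carbonylative pathway. The alkyne may couple at the aryl–palladium stage before CO is taken up, the aroyl palladium species may be captured by the amine solvent, or oxidative addition at the doubly ortho-substituted, electron-rich iodide may be too slow for either to matter.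
The fallback sets out from 10 and 17 and returns at 19, hence at 21. It brings in C4 as a formyl group and makes C4–C3 by acetylide addition.
- Phenol 10 is protected with MOMCl and iPr2NEt in CH2Cl2 as 1-(benzyloxy)-2-iodo-3-(methoxymethoxy)-4,5,6-trimethoxybenzene F1.
- Iodine–magnesium exchange with iPrMgCl·LiCl in THF at −20 °C and quenching with DMF give 2-(benzyloxy)-6-(methoxymethoxy)-3,4,5-trimethoxybenzaldehyde F2.
- Alkyne 17 is deprotonated with n-BuLi in THF at −78 °C and added to F2 to give racemic 1-[2-(benzyloxy)-6-(methoxymethoxy)-3,4,5-trimethoxyphenyl]-3-[4,5-bis(benzyloxy)-2-methoxyphenyl]prop-2-yn-1-ol F3.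
- MnO2 in CH2Cl2 oxidises F3 to 1-[2-(benzyloxy)-6-(methoxymethoxy)-3,4,5-trimethoxyphenyl]-3-[4,5-bis(benzyloxy)-2-methoxyphenyl]prop-2-yn-1-one F4.
- HCl in MeOH removes the acetal to give 19, which is closed to 21 through 20 in Et2NH without palladium or CO.

**Step 11.** Epoxidation of the electron-poor C2–C3 double bond is slow. The excess oxidant may instead attack the benzylic C–H bonds of the three benzyl ethers or the electron-rich rings.
The fallback sets out from 21 and returns at 23. It makes the C3–O bond from a C3 anion instead of an epoxide. Deprotonation at C3 with LiN(iPr)2 in THF at −78 °C (the C3–H of a flavone is its most acidic C–H) and trapping with B(OMe)3 give dimethyl {5-(benzyloxy)-2-[4,5-bis(benzyloxy)-2-methoxyphenyl]-6,7,8-trimethoxy-4-oxo-4H-chromen-3-yl}boronate F5. Oxidation with AcOH/H2O2 in the same flask gives 23.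

**Step 5.** The electrophilic iodine source may oxidise the very electron-rich phenol (oxidative demethylation at the methoxy group para to the hydroxyl) instead of substituting it. The iodine may also be lost again by protodeiodination on acidic handling.
The fallback sets out from 9 and returns at 10. It replaces electrophilic substitution by directed ortho-metalation.
- Phenol 9 is protected with MOMCl and iPr2NEt as 1-(benzyloxy)-5-(methoxymethoxy)-2,3,4-trimethoxybenzene F6.
- n-BuLi in THF at 0 °C removes the single ring proton, which lies between the two directing oxygens.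
- Iodine gives 1-(benzyloxy)-2-iodo-3-(methoxymethoxy)-4,5,6-trimethoxybenzene F1, the same compound as in the fallback for step 10.
- HCl in MeOH frees 10.

**Step 9.** Addition of the diazophosphonate anion to the electron-rich, ortho-substituted aldehyde may be slower than base-induced decomposition of the reagent, which would leave the aldehyde unconverted.
The fallback sets out from 14 and returns at 17. It makes the aryl–alkyne bond by cross-coupling instead of homologation.
- NIS in MeCN iodinates 14 at the same position that is formylated in step 8, giving 1,2-bis(benzyloxy)-4-iodo-5-methoxybenzene F7.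
- Sonogashira coupling with trimethylsilylacetylene (PdCl2(PPh3)2, CuI, Et3N, THF) gives {[4,5-bis(benzyloxy)-2-methoxyphenyl]ethynyl}trimethylsilane F8.
- K2CO3 in MeOH removes the silyl group to give 17.

**Step 13.** Cleavage of the hindered benzyl ether at O5 may be incomplete. Prolonged exposure may start to reduce the C2–C3 double bond, and the liberated catechol may oxidise in air during work-up.
The fallback sets out from 24 and gives 25 directly, by Lewis acid cleavage instead of hydrogenolysis. BCl3 with pentamethylbenzene as benzyl cation scavenger is used in CH2Cl2 at −78 °C and quenched cold, so that the methyl ethers next to the carbonyl are not attacked.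

## Further compounds

F1 | step 10 | 1-(benzyloxy)-2-iodo-3-(methoxymethoxy)-4,5,6-trimethoxybenzene | COCOc1c(I)c(OCc2ccccc2)c(OC)c(OC)c1OC
F2 | step 10 | 2-(benzyloxy)-6-(methoxymethoxy)-3,4,5-trimethoxybenzaldehyde | COCOc1c(C=O)c(OCc2ccccc2)c(OC)c(OC)c1OC
F3 | step 10 | 1-[2-(benzyloxy)-6-(methoxymethoxy)-3,4,5-trimethoxyphenyl]-3-[4,5-bis(benzyloxy)-2-methoxyphenyl]prop-2-yn-1-ol (racemate, one enantiomer drawn) | COCOc1c([C@H](O)C#Cc2cc(OCc3ccccc3)c(OCc3ccccc3)cc2OC)c(OCc2ccccc2)c(OC)c(OC)c1OC
F4 | step 10 | 1-[2-(benzyloxy)-6-(methoxymethoxy)-3,4,5-trimethoxyphenyl]-3-[4,5-bis(benzyloxy)-2-methoxyphenyl]prop-2-yn-1-one | COCOc1c(C(=O)C#Cc2cc(OCc3ccccc3)c(OCc3ccccc3)cc2OC)c(OCc2ccccc2)c(OC)c(OC)c1OC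
F5 | step 11 | dimethyl {5-(benzyloxy)-2-[4,5-bis(benzyloxy)-2-methoxyphenyl]-6,7,8-trimethoxy-4-oxo-4H-chromen-3-yl}boronate | COB(OC)c1c(-c2cc(OCc3ccccc3)c(OCc3ccccc3)cc2OC)oc2c(OC)c(OC)c(OC)c(OCc3ccccc3)c2c1=O
F6 | step 5 | 1-(benzyloxy)-5-(methoxymethoxy)-2,3,4-trimethoxybenzene | COCOc1cc(OCc2ccccc2)c(OC)c(OC)c1OC
F7 | step 9 | 1,2-bis(benzyloxy)-4-iodo-5-methoxybenzene | COc1cc(OCc2ccccc2)c(OCc2ccccc2)cc1I
F8 | step 9 | {[4,5-bis(benzyloxy)-2-methoxyphenyl]ethynyl}trimethylsilane | COc1cc(OCc2ccccc2)c(OCc2ccccc2)cc1C#C[Si](C)(C)C
F0 | step 13 | none | none
A1 | alternative 1 | 5-hydroxy-3,6,7,8,2'-pentamethoxy-4',5'-(diphenylmethylenedioxy)flavone | COc1c(OC)c(O)c2c(=O)c(OC)c(-c3cc4c(cc3OC)OC(c3ccccc3)(c3ccccc3)O4)oc2c1OC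
A2 | alternative 1 | 6,8,2'-tribromo-5-hydroxy-3,7-dimethoxy-4',5'-(diphenylmethylenedioxy)flavone | COc1c(Br)c(O)c2c(=O)c(OC)c(-c3cc4c(cc3Br)OC(c3ccccc3)(c3ccccc3)O4)oc2c1Br
A3 | alternative 1 | quercetin (3,5,7,3',4'-pentahydroxyflavone) | O=c1c(O)c(-c2ccc(O)c(O)c2)oc2cc(O)cc(O)c12
A4 | alternative 2 | 4',5'-dibenzyloxy-5,7-dihydroxy-3,6,8,2'-tetramethoxyflavone | COc1cc(OCc2ccccc2)c(OCc2ccccc2)cc1-c1oc2c(OC)c(O)c(OC)c(O)c2c(=O)c1OC
A5 | alternative 2 | methyl 9-[4,5-bis(benzyloxy)-2-methoxyphenyl]-2,4,8-trimethoxy-3,5,7,9-tetraoxononanoate (mixture of stereoisomers at three epimerisable methine carbons) | COC(=O)C(OC)C(=O)C(OC)C(=O)CC(=O)C(OC)C(=O)c1cc(OCc2ccccc2)c(OCc2ccccc2)cc1OC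
A6 | alternative 3 | 2,3-trans-3,4-cis-5,4',5'-tribenzyloxy-6,7,8,2'-tetramethoxyflavan-3,4-diol (racemate, one enantiomer drawn) | O[C@@H]1[C@@H](c2cc(OCc3ccccc3)c(OCc3ccccc3)cc2OC)Oc2c(OC)c(OC)c(OC)c(OCc3ccccc3)c2[C@@H]1O
A7 | alternative 3 | 2-(benzyloxy)-6-{1-[4,5-bis(benzyloxy)-2-methoxyphenyl]-2-oxoethoxy}-3,4,5-trimethoxybenzaldehyde (racemate, one enantiomer drawn) | O=C[C@H](Oc1c(OC)c(OC)c(OC)c(OCc2ccccc2)c1C=O)c1cc(OCc2ccccc2)c(OCc2ccccc2)cc1OC
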